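## Retrosynthetic overview
1. The target is (all-E,3S,4R,3'R)-7,8,7',8'-tetradehydro-β,β-carotene-3,4,3'-triol. Cutting C11=C12 and C11'=C12' gives C15 (ring A) + C10 dialdehyde + C15 (ring B), joined by two successive Wittig olefinations.
2. Both C15 tributylphosphonium salts come from one allylic chloride. Ring B differs only in its C4'–O bond, made on that chloride by a SeO2 ene reaction followed by a [2,3]-sigmatropic rearrangement, cis to the C3' carbinol.
3. The chloride is cut at C6–C7 (Sonogashira) into the enol triflate of (4R,6R)-actinol and (E)-3-methylpent-2-en-4-yn-1-ol.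
4. No ring is built. Both six-membered rings, with C3 and C3', are bought as actinol, and ring A and ring B diverge only at the chloride.

Assumption: (4R,6R)-actinol (the fermentation-derived bulk intermediate of zeaxanthin manufacture), (E)-3-methylpent-2-en-4-yn-1-ol and 2,7-dimethylocta-2,4,6-trienedial are bought. The comments use carotenoid numbering.

## Route

Step 1
Reactants: 1 (4R,6R)-4-hydroxy-2,2,6-trimethylcyclohexan-1-one ((−)-actinol)
Product: 2 (4R,6R)-2,2,6-trimethyl-4-(trimethylsilyloxy)cyclohexan-1-one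
Conditions: TMSCl, imidazole, CH2Cl2, 0 °C → rt
Reagents that add atoms: chlorotrimethylsilane, C[Si](C)(C)Cl
Why: O-silylation removes the acidic carbinol proton, so the next step needs one equivalent of amide base and no alkoxide can be triflated; neither stereocentre is touched.

Step 2
Reactants: 2 (4R,6R)-2,2,6-trimethyl-4-(trimethylsilyloxy)cyclohexan-1-one
Product: 5 (4R)-4-hydroxy-2,6,6-trimethylcyclohex-1-en-1-yl trifluoromethanesulfonate, via lithium enolate 3 (not isolated), via O-TMS enol triflate 4 (not isolated)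
Conditions: LiN(iPr)2, THF, −78 → 0 °C; PhNTf2, −78 °C → rt; then 1 M HCl, THF, rt
Reagents that add atoms: N-phenylbis(trifluoromethanesulfonimide), O=S(=O)(N(c1ccccc1)S(=O)(=O)C(F)(F)F)C(F)(F)F
Why: The ketone has a single α-hydrogen, so enolate O-triflation can give only the tetrasubstituted C5=C6 enol triflate, the labile TMS ether falls off in the acidic work-up, and the remote carbinol centre (later C3 and C3') stays (R).

Step 3
Reactants: 5 (4R)-4-hydroxy-2,6,6-trimethylcyclohex-1-en-1-yl trifluoromethanesulfonate; 6 (2E)-3-methylpent-2-en-4-yn-1-ol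
Product: 7 (1R)-4-[(3E)-5-hydroxy-3-methylpent-3-en-1-yn-1-yl]-3,5,5-trimethylcyclohex-3-en-1-ol
Conditions: Pd(PPh3)4 (5 mol %), CuI (10 mol %), Et3N, DMF, rt, degassed
Reagents that add atoms: none
Why: In this Sonogashira coupling zerovalent palladium inserts into the vinyl C–OTf bond and takes up the copper acetylide, forming C6–C7 with both free hydroxyls tolerated and the 9E alkene retained.

Step 4
Reactants: 7 (1R)-4-[(3E)-5-hydroxy-3-methylpent-3-en-1-yn-1-yl]-3,5,5-trimethylcyclohex-3-en-1-ol
Product: 9 (1R)-4-[(3E)-5-chloro-3-methylpent-3-en-1-yn-1-yl]-3,5,5-trimethylcyclohex-3-en-1-ol, via alkoxysulfonium chloride 8 (not isolated)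
Conditions: NCS, Me2S, CH2Cl2, −20 → 0 °C
Reagents that add atoms: N-chlorosuccinimide, O=C1CCC(=O)N1Cl
Why: In the Corey–Kim halogenation only the allylic alkoxysulfonium salt is displaced by chloride (SN2, neutral, no 9E/9Z scrambling), while any salt formed at the saturated ring carbinol reverts to the alcohol on work-up.

Step 5
Reactants: 9 (1R)-4-[(3E)-5-chloro-3-methylpent-3-en-1-yn-1-yl]-3,5,5-trimethylcyclohex-3-en-1-ol
Product: 10 tributyl{(2E)-5-[(4R)-4-hydroxy-2,6,6-trimethylcyclohex-1-en-1-yl]-3-methylpent-2-en-4-yn-1-yl}phosphonium chloride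
Conditions: PBu3, MeCN, rt, argon
Reagents that add atoms: tributylphosphine, CCCCP(CCCC)CCCC
Why: SN2 quaternisation of the phosphine by the primary allylic chloride runs without acid, so no allyl cation forms and the 9E geometry and the carbinol are kept.

Step 6
Reactants: 9 (1R)-4-[(3E)-5-chloro-3-methylpent-3-en-1-yn-1-yl]-3,5,5-trimethylcyclohex-3-en-1-ol
Product: 13 (1S,2R)-4-[(3E)-5-chloro-3-methylpent-3-en-1-yn-1-yl]-3,5,5-trimethylcyclohex-3-ene-1,2-diol (cis-diol), via allylseleninic acid 11 (not isolated), via divalent selenium ester 12 (not isolated)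
Conditions: SeO2 (0.5 equiv), t-BuOOH (2.5 equiv, decane), CH2Cl2, 0 °C → rt, stopped at about 70 % conversion; aq Na2S2O3/NaHCO3
Reagents that add atoms: selenium dioxide, O=[Se]=O (hands over the oxygen atom); tert-butyl hydroperoxide, CC(C)(C)OO (restores SeO2 and is the net oxygen source)
Why: In this Riley/Sharpless–Umbreit allylic hydroxylation the ene reaction removes the pseudo-axial C4–H on the face that carries the equatorial C3–OH and lies opposite the pseudo-axial C1 methyl, and allylseleninic acid 11 then passes oxygen suprafacially from C6 to C4 in a [2,3]-sigmatropic rearrangement (ring CH2 preferred over CH3, chain alkene deactivated by the allylic chloride), so the new carbinol is (4R), cis to the bought centre, just as cholesterol gives its 3β,4β-diol.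

Step 7
Reactants: 13 (1S,2R)-4-[(3E)-5-chloro-3-methylpent-3-en-1-yn-1-yl]-3,5,5-trimethylcyclohex-3-ene-1,2-diol
Product: 14 tributyl{(2E)-5-[(3R,4S)-3,4-dihydroxy-2,6,6-trimethylcyclohex-1-en-1-yl]-3-methylpent-2-en-4-yn-1-yl}phosphonium chloride
Conditions: PBu3, MeCN, rt, argon
Reagents that add atoms: tributylphosphine, CCCCP(CCCC)CCCC
Why: The neutral SN2 quaternisation touches only the primary allylic chloride, so the acid-labile allylic C4 carbinol is never exposed to ionising conditions.

Step 8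
Reactants: 10 tributyl{(2E)-5-[(4R)-4-hydroxy-2,6,6-trimethylcyclohex-1-en-1-yl]-3-methylpent-2-en-4-yn-1-yl}phosphonium chloride; 15 (2E,4E,6E)-2,7-dimethylocta-2,4,6-trienedial
Product: 17 (all-E,3R)-3-hydroxy-7,8-didehydro-12'-apo-β-caroten-12'-al, via ring A ylide 16 (not isolated)
Conditions: 15 (2.5 equiv), NaOMe (1.3 equiv), CH2Cl2/MeOH, 0 °C → rt, dark, argon
Reagents that add atoms: none
Why: In this Wittig olefination the excess dialdehyde holds the reaction at mono-condensation, the free hydroxyl is tolerated, and the trialkylphosphonium allyl ylide gives the 11E alkene without isomerising C9=C10.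

Step 9
Reactants: 14 tributyl{(2E)-5-[(3R,4S)-3,4-dihydroxy-2,6,6-trimethylcyclohex-1-en-1-yl]-3-methylpent-2-en-4-yn-1-yl}phosphonium chloride; 17 (all-E,3R)-3-hydroxy-7,8-didehydro-12'-apo-β-caroten-12'-al
Product: 19 (all-E,3S,4R,3'R)-7,8,7',8'-tetradehydro-β,β-carotene-3,4,3'-triol (target), via ring B ylide 18 (not isolated)
Conditions: 14 (1.3 equiv), NaOMe (2 equiv), CH2Cl2/MeOH, rt, dark, argon; chromatography on Et3N-deactivated silica, crystallisation from CH2Cl2/hexane
Reagents that add atoms: none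
Why: The second Wittig olefination closes C11'=C12' (E) under basic conditions that none of the three carbinol centres or the polyene responds to, so the unprotected triol is obtained directly.

## Compound list
1 | (4R,6R)-4-hydroxy-2,2,6-trimethylcyclohexan-1-one (actinol) | CC1(C)C[C@H](O)C[C@@H](C)C1=O | starting material
2 | (4R,6R)-2,2,6-trimethyl-4-(trimethylsilyloxy)cyclohexan-1-one | CC1(C)C[C@H](O[Si](C)(C)C)C[C@@H](C)C1=O | intermediate
3 | lithium (4R)-2,6,6-trimethyl-4-(trimethylsilyloxy)cyclohex-1-en-1-olate | CC1=C([O-])C(C)(C)C[C@H](O[Si](C)(C)C)C1.[Li+] | intermediate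
4 | (4R)-2,6,6-trimethyl-4-(trimethylsilyloxy)cyclohex-1-en-1-yl trifluoromethanesulfonate | CC1=C(OS(=O)(=O)C(F)(F)F)C(C)(C)C[C@H](O[Si](C)(C)C)C1 | intermediate
5 | (4R)-4-hydroxy-2,6,6-trimethylcyclohex-1-en-1-yl trifluoromethanesulfonate | CC1=C(OS(=O)(=O)C(F)(F)F)C(C)(C)C[C@H](O)C1 | intermediate
6 | (2E)-3-methylpent-2-en-4-yn-1-ol | C#C/C(C)=C/CO | starting material
7 | (1R)-4-[(3E)-5-hydroxy-3-methylpent-3-en-1-yn-1-yl]-3,5,5-trimethylcyclohex-3-en-1-ol | CC1=C(C#C/C(C)=C/CO)C(C)(C)C[C@H](O)C1 | intermediate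
8 | dimethyl alkoxysulfonium chloride of the primary alcohol of 7 | CC1=C(C#C/C(C)=C/CO[S+](C)C)C(C)(C)C[C@H](O)C1.[Cl-] | intermediate
9 | (1R)-4-[(3E)-5-chloro-3-methylpent-3-en-1-yn-1-yl]-3,5,5-trimethylcyclohex-3-en-1-ol | CC1=C(C#C/C(C)=C/CCl)C(C)(C)C[C@H](O)C1 | intermediate
10 | ring A C15 tributylphosphonium chloride, (4R)-4-hydroxy, 9E | CC1=C(C#C/C(C)=C/C[P+](CCCC)(CCCC)CCCC)C(C)(C)C[C@H](O)C1.[Cl-] | intermediate
11 | allylseleninic acid: Se on C6, cis to the C3–OH, alkene shifted to C4=C5 | CC1=C[C@@H](O)CC(C)(C)[C@@]1(C#C/C(C)=C/CCl)[Se](=O)O | intermediate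
12 | divalent selenium ester (C4–O–Se–OH) of 13 | CC1=C(C#C/C(C)=C/CCl)C(C)(C)C[C@H](O)[C@@H]1O[Se]O | intermediate
13 | (1S,2R)-4-[(3E)-5-chloro-3-methylpent-3-en-1-yn-1-yl]-3,5,5-trimethylcyclohex-3-ene-1,2-diol | CC1=C(C#C/C(C)=C/CCl)C(C)(C)C[C@H](O)[C@@H]1O | intermediate
14 | ring B C15 tributylphosphonium chloride, (3R,4S)-3,4-dihydroxy (cis), 9E | CC1=C(C#C/C(C)=C/C[P+](CCCC)(CCCC)CCCC)C(C)(C)C[C@H](O)[C@@H]1O.[Cl-] | intermediate
15 | (2E,4E,6E)-2,7-dimethylocta-2,4,6-trienedial | O=C/C(C)=C/C=C/C=C(\C)C=O | starting material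
16 | ring A tributylphosphonium ylide | CC1=C(C#C/C(C)=C/C=P(CCCC)(CCCC)CCCC)C(C)(C)C[C@H](O)C1 | intermediate
17 | (all-E,3R)-3-hydroxy-7,8-didehydro-12'-apo-β-caroten-12'-al | CC1=C(C#C/C(C)=C/C=C/C(C)=C/C=C/C=C(\C)C=O)C(C)(C)C[C@H](O)C1 | intermediate
18 | ring B tributylphosphonium ylide | CC1=C(C#C/C(C)=C/C=P(CCCC)(CCCC)CCCC)C(C)(C)C[C@H](O)[C@@H]1O | intermediate
19 | (all-E,3S,4R,3'R)-7,8,7',8'-tetradehydro-β,β-carotene-3,4,3'-triol | CC1=C(C#C/C(C)=C/C=C/C(C)=C/C=C/C=C(C)/C=C/C=C(\C)C#CC2=C(C)[C@@H](O)[C@@H](O)CC2(C)C)C(C)(C)C[C@H](O)C1 | target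

## Count and risks
Total steps: 9. Longest linear sequence: 7 (steps 1, 2, 3, 4, 6, 7, 9; the branch 1, 2, 3, 4, 5, 8, 9 is equally long).

**Step 6 is the most likely to fail.** C6 is fully substituted and sits next to the gem-dimethyl carbon, so the ene step may be slow. The doubly activated C4 carbinol can also be oxidised further to the enone, and the C9 methyl is a possible second site.
- The fallback sets out from 9 and comes back at 13. It sets C4 by carbonyl reduction instead of C–O transfer.
- Allylic C–H oxidation with dirhodium tetracaprolactamate Rh2(cap)4 and t-BuOOH (K2CO3, CH2Cl2) gives (6S)-3-[(3E)-5-chloro-3-methylpent-3-en-1-yn-1-yl]-6-hydroxy-2,4,4-trimethylcyclohex-2-en-1-one F1. This is also the over-oxidation product of step 6, so that material can be recycled here.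
- LiBH(s-Bu)3 (2.2 equiv, THF, −78 °C) then attacks the fully β-substituted enone 1,2 along the equatorial trajectory. This places the new hydroxyl pseudo-axial and cis to C3–OH, giving 13. At this temperature the allylic chloride should survive.

**Step 8 is the second risk.** A symmetrical dialdehyde has to react only once, and alloxanthin from double condensation costs ring A salt.
- The fallback sets out from 15 and comes back at 17.
- HC(OMe)3 (1 equiv) with catalytic p-TsOH in MeOH at 0 °C converts the cheap dialdehyde into (2E,4E,6E)-8,8-dimethoxy-2,7-dimethylocta-2,4,6-trienal F2, separated from diacetal and recovered 15.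
- Ylide 16, generated from 10 with NaOMe, then meets a single aldehyde and gives the (all-E,3R)-3-hydroxy-7,8-didehydro-12'-apo-β-caroten-12'-al dimethyl acetal F3.
- Dilute aqueous H2SO4 in acetone at 0 °C releases 17. This fragment has no allylic carbinol, so it tolerates the acid.

**Step 9 is the third risk.** The ylide of an unprotected diol salt may react slowly, may give 11'Z material, or may isomerise at C9'.
- The fallback sets out from 13 and comes back at 19.
- Michaelis–Becker substitution with NaP(O)(OEt)2 (THF, 0 °C → rt) gives diethyl {(2E)-5-[(3R,4S)-3,4-dihydroxy-2,6,6-trimethylcyclohex-1-en-1-yl]-3-methylpent-2-en-4-yn-1-yl}phosphonate F4.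
- Horner–Wadsworth–Emmons olefination of 17 with F4 (KOt-Bu, 3.2 equiv, THF, −78 → 0 °C) gives 19 with the higher E selectivity of allyl phosphonates and a water-soluble phosphorus residue.

## Further compounds
F1 | step 6 | (6S)-3-[(3E)-5-chloro-3-methylpent-3-en-1-yn-1-yl]-6-hydroxy-2,4,4-trimethylcyclohex-2-en-1-one | CC1=C(C#C/C(C)=C/CCl)C(C)(C)C[C@H](O)C1=O
F2 | step 8 | (2E,4E,6E)-8,8-dimethoxy-2,7-dimethylocta-2,4,6-trienal | O=C/C(C)=C/C=C/C=C(\C)C(OC)OC
F3 | step 8 | (all-E,3R)-3-hydroxy-7,8-didehydro-12'-apo-β-caroten-12'-al dimethyl acetal | CC1=C(C#C/C(C)=C/C=C/C(C)=C/C=C/C=C(\C)C(OC)OC)C(C)(C)C[C@H](O)C1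
F4 | step 9 | diethyl {(2E)-5-[(3R,4S)-3,4-dihydroxy-2,6,6-trimethylcyclohex-1-en-1-yl]-3-methylpent-2-en-4-yn-1-yl}phosphonate | CC1=C(C#C/C(C)=C/CP(=O)(OCC)OCC)C(C)(C)C[C@H](O)[C@@H]1O
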